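**Overview**

- Cuts: the C2–O–C5 bridge is opened to a 5-hydroxy-2-ketone, the C5–O bond is removed as the ene retron of an E C4=C5 alkene, and the ten-membered carbocycle is cut at both C3–C2 and C2–C1 with loss of C2 as CO. The O8 ester, C6–C7 with O6–C12, C11–C13 and C8–C9 follow.
- Enabling feature: the hemiketal carbon C2 is a masked ketone between two allylic methylenes, C3 (on C4=C5) and C1 (on C10=C14, where C1 and C14 are interchangeable CH2 termini), so CO can be set between two allyl ends to close the C1–C10 ring.
- Forward: a bis-allylstannane and an ynal give the C7–C14 arm carrying an allylboronate and an allylstannane, and prenyl acetate gives the C3–C6 chloro-enal. Their union builds the γ-lactone first, the carbonylative allyl–allyl closure builds the ten-membered ring, and the oxolane bridge forms last by transannular hemiketalisation.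
- Stereochemistry: C8 comes from an allylation catalysed by (S)-BINOL/Ti(OiPr)4 (the only reagent-controlled centre). C7 and C6 arise together in the chair allylboration (anti adduct, trans lactone, face dictated by C8). C5 comes from singlet oxygen on the outer face of the ring alkene, and C2 follows thermodynamically from the bridge.

Key step: step 14

Remark: C1–C15 are the germacrane positions of the target; the CIP letters at C6 and C7 change with the substituents along the route while the spatial arrangement stays that of the target, and the (S)-BINOL catalyst is assumed to show with the ynal the facial sense it shows with other aldehydes.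

**Route**

Step 1
Reactants: 1 3-chloro-2-(chloromethyl)prop-1-ene
Product: 3 2-methylenepropane-1,3-diylbis(tributylstannane), via 3-chloro-2-[(tributylstannyl)methyl]prop-1-ene 2 (not isolated)
Conditions: Bu3SnH, LiN(i-Pr)2, THF, 0 °C; then 1, −78 °C to rt
Reagents that add atoms: tributyltin hydride, CCCC[SnH](CCCC)CCCC (used as its lithium derivative tributylstannyllithium, [Li][Sn](CCCC)(CCCC)CCCC)
Why: Two successive SN2 displacements of primary allylic chloride by the stannyl anion (the mono-stannane 2 reacts on in the same flask) give the known conjunctive bis-allylstannane, and no stereocentre is involved.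

Step 2
Reactants: 4 3,3-diethoxyprop-1-yne
Product: 6 methyl 4,4-diethoxybut-2-ynoate, via lithium 3,3-diethoxyprop-1-yn-1-ide 5 (not isolated)
Conditions: n-BuLi, THF, −78 °C; then ClCO2Me, −78 to 0 °C
Reagents that add atoms: methyl chloroformate, COC(=O)Cl
Why: Deprotonation of the terminal alkyne and C-acylation of the lithium acetylide by the chloroformate is a standard ynoate synthesis to which the acetal is inert.

Step 3
Reactants: 6 methyl 4,4-diethoxybut-2-ynoate
Product: 7 methyl 4-oxobut-2-ynoate
Conditions: HCO2H (neat), rt; concentrated cold and used at once as a CH2Cl2 solution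
Reagents that add atoms: formic acid, OC=O (supplies the carbonyl oxygen)
Why: Acid-mediated transacetalisation to ethyl formate unmasks the aldehyde without the aqueous base or strong nucleophiles that the doubly activated alkyne would not survive.

Step 4
Reactants: 3 2-methylenepropane-1,3-diylbis(tributylstannane) (2.5 equiv); 7 methyl 4-oxobut-2-ynoate
Product: 9 methyl (4S)-4-hydroxy-6-[(tributylstannyl)methyl]hept-6-en-2-ynoate, via O-tributylstannyl ether 8 (not isolated)
Conditions: (S)-BINOL (20 mol%), Ti(OiPr)4 (10 mol%), 4 Å MS, CH2Cl2, −20 °C; aq. NaHCO3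
Reagents that add atoms: none
Why: Keck asymmetric allylation, in which the catalyst formed from (S)-BINOL and Ti(OiPr)4 activates the ynal and one allylstannane arm adds by SE2′ to its Si face to form C8–C9 and set C8 as S, while the excess of 3 keeps the second arm from reacting and the tin ether 8 is hydrolysed on work-up.

Step 5
Reactants: 9 methyl (4S)-4-hydroxy-6-[(tributylstannyl)methyl]hept-6-en-2-ynoate
Product: 10 methyl (4S)-4-[(triethylsilyl)oxy]-6-[(tributylstannyl)methyl]hept-6-en-2-ynoate
Conditions: Et3SiCl, imidazole, CH2Cl2, 0 °C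
Reagents that add atoms: chlorotriethylsilane, CC[Si](Cl)(CC)CC
Why: Imidazole-assisted silylation of a secondary alcohol is mild enough for the allylstannane and the ynoate, and the silyl ether keeps O8 away from the aluminium hydride and from butenolide formation in the next step.

Step 6
Reactants: 10 methyl (4S)-4-[(triethylsilyl)oxy]-6-[(tributylstannyl)methyl]hept-6-en-2-ynoate; 11 2-(iodomethyl)-4,4,5,5-tetramethyl-1,3,2-dioxaborolane
Product: 13 methyl (2Z,4S)-2-[(4,4,5,5-tetramethyl-1,3,2-dioxaborolan-2-yl)methyl]-4-[(triethylsilyl)oxy]-6-[(tributylstannyl)methyl]hepta-2,6-dienoate, via diisobutylalanyl acrylate 12 (not isolated)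
Conditions: i-Bu2AlH, HMPA, THF, 0 °C; then 11, 0 °C to rt
Reagents that add atoms: none
Why: Conjugate hydroalumination of the ynoate by i-Bu2AlH/HMPA is a syn addition that puts H on C7 and aluminium on C11, and C-alkylation of the alanyl acrylate 12 by the iodomethylboronate with retention forms C11–C13 and leaves C8 cis to the ester (Z), the geometry needed for an anti allylboration, with C8 untouched.

Step 7
Reactants: 14 prenyl acetate (3-methylbut-2-en-1-yl acetate)
Product: 15 (E)-4-hydroxy-3-methylbut-2-en-1-yl acetate
Conditions: SeO2 (0.4 equiv), t-BuOOH (2 equiv), CH2Cl2, 0 °C to rt, stopped before over-oxidation to the enal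
Reagents that add atoms: tert-butyl hydroperoxide, CC(C)(C)OO; selenium dioxide, O=[Se]=O (catalytic oxygen carrier)
Why: Selenium dioxide allylic oxidation (ene reaction then [2,3]-sigmatropic shift, with t-BuOOH as terminal oxidant) hydroxylates the methyl group trans to the chain of a trisubstituted alkene, which fixes the E geometry.

Step 8
Reactants: 15 (E)-4-hydroxy-3-methylbut-2-en-1-yl acetate
Product: 17 (E)-4-chloro-3-methylbut-2-en-1-yl acetate, via allylic mesylate 16 (not isolated)
Conditions: MsCl, 2,4,6-collidine, LiCl, DMF, 0 °C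
Reagents that add atoms: lithium chloride, [Li+].[Cl-]
Why: Collington–Meyers chlorination, in which the allylic mesylate 16 is displaced in the flask by chloride in an SN2 reaction without allylic transposition or loss of the E geometry.

Step 9
Reactants: 17 (E)-4-chloro-3-methylbut-2-en-1-yl acetate
Product: 18 (E)-4-chloro-3-methylbut-2-en-1-ol
Conditions: i-Bu2AlH (2.2 equiv), CH2Cl2, −78 °C; aq. KNaC4H4O6
Reagents that add atoms: none
Why: Hydride cleavage of the acetate at low temperature frees the primary alcohol without an alkoxide in a protic medium that could displace the allylic chloride.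

Step 10
Reactants: 18 (E)-4-chloro-3-methylbut-2-en-1-ol
Product: 19 (E)-4-chloro-3-methylbut-2-enal
Conditions: MnO2 (activated, excess), CH2Cl2, rt; filtered and used without storage
Reagents that add atoms: none
Why: MnO2 oxidises allylic alcohols selectively under neutral heterogeneous conditions, so the E enal should be obtained with the allylic chloride intact.

Step 11
Reactants: 13 methyl (2Z,4S)-2-[(4,4,5,5-tetramethyl-1,3,2-dioxaborolan-2-yl)methyl]-4-[(triethylsilyl)oxy]-6-[(tributylstannyl)methyl]hepta-2,6-dienoate; 19 (E)-4-chloro-3-methylbut-2-enal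
Product: 21 (4S,5R)-5-[(E)-3-chloro-2-methylprop-1-en-1-yl]-3-methylidene-4-[(1S)-1-[(triethylsilyl)oxy]-3-[(tributylstannyl)methyl]but-3-en-1-yl]oxolan-2-one, via O-boryl hydroxy ester 20 (not isolated)
Conditions: toluene (1 M), 4 Å MS, 85 °C, sealed vessel, no acid or Lewis acid
Reagents that add atoms: none
Why: Thermal allylboration of a 2-alkoxycarbonyl allylboronate through a closed six-membered chair transition state forms C6–C7 with C8 (trans to CH2B) equatorial, so the adduct is anti and the O-boryl alkoxide of 20 closes onto the methyl ester to the trans lactone; A(1,3) strain with the cis ester turns the C8–H bond into the alkene plane and the aldehyde adds to the face of C7 anti to the silyloxy group, which gives the C6 and C7 configuration of the target relative to 8S, and the acid-free medium spares the allylstannane and the allylic chloride.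

Step 12
Reactants: 21 the triethylsilyl-protected trans lactone
Product: 22 (4R,5R)-5-[(E)-3-chloro-2-methylprop-1-en-1-yl]-4-[(1S)-1-hydroxy-3-[(tributylstannyl)methyl]but-3-en-1-yl]-3-methylideneoxolan-2-one
Conditions: HF·pyridine, pyridine (excess), THF, 0 °C
Reagents that add atoms: none
Why: Fluoride cleavage of the labile triethylsilyl ether in a pyridine-buffered medium that is too weakly acidic to protodestannylate the allylstannane and not basic enough to move the lactone to O8 or to displace the allylic chloride.

Step 13
Reactants: 22 the C8 alcohol; 23 tiglic acid ((E)-2-methylbut-2-enoic acid)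
Product: 25 (1S)-1-[(2R,3R)-2-[(E)-3-chloro-2-methylprop-1-en-1-yl]-4-methylidene-5-oxooxolan-3-yl]-3-[(tributylstannyl)methyl]but-3-en-1-yl (E)-2-methylbut-2-enoate, via tiglic 2,4,6-trichlorobenzoic anhydride 24 (not isolated)
Conditions: 23, 2,4,6-trichlorobenzoyl chloride, Et3N, toluene, rt; then 22, DMAP (cat.), 0 °C to rt
Reagents that add atoms: none
Why: Yamaguchi esterification, in which the mixed anhydride 24 passes its tigloyl group through the acylpyridinium to the secondary O8 with retention at C8; the E acyl geometry is the stable one, and catalytic DMAP at low temperature limits quaternisation of the allylic chloride.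

Step 14
Reactants: 25 the seco allylic chloride/allylstannane 8-tiglate; 26 carbon monoxide
Product: 27 (4E,6R,7R,8S)-2-oxogermacra-4,10(14),11(13)-trien-12,6-olid-8-yl (E)-2-methylbut-2-enoate
Conditions: Pd2(dba)3 (5 mol%), AsPh3 (20 mol%), CO (4 atm), THF, 50 °C; 25 added by syringe pump over 12 h (final 1 mM)
Reagents that add atoms: none
Why: Proposed new method: zerovalent palladium ionises the primary allylic C3–Cl bond, CO inserts at the unhindered C3 terminus to give a β,γ-unsaturated acylpalladium chloride with the E C4=C5 geometry kept (syn π-allyl), the 2-substituted allylstannane transmetallates and reductive elimination joins C2 to C1, so that C3–C2 and C2–C1 form in one operation with CO as C2. The closest known reaction type is the intermolecular palladium-catalysed carbonylative coupling of allyl chlorides with allylstannanes to diallyl ketones, together with macrocyclic carbonylative Stille closures of vinyl partners, and the ten-membered allyl/allyl closure is the extrapolation. The ten-membered carbocycle closes end to end (endo mode) by reductive elimination from an eleven-membered acyl(allyl)palladacycle, helped by slow addition at high dilution and by the four sp2 ring atoms (C2, C4, C5, C10), the trans lactone and the E alkene that restrict the chain. No stereocentre is created, and C6, C7 and C8 are untouched in the neutral medium, which also keeps both β,γ-unsaturated ketone flanks, the α-methylene lactone and the tiglate out of conjugation or addition. The step needs CO insertion instead of direct allyl–allyl coupling (secured by CO pressure), one regioisomer (C1 and C14 are identical CH2 termini, so SE2 and SE2′ give the same ketone, and C3 is the primary π-allyl terminus), ionisation of C3–Cl and not of the secondary allylic C6–O lactone bond (a primary chloride ionises far faster), and no oxygen trap for the acylpalladium (O8 is already acylated and C5 is still unoxidised).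

Step 15
Reactants: 27 the macrocyclic 2-ketone
Product: 28 (5S,6S,7R,8S)-5-hydroperoxy-2-oxogermacra-4(15),10(14),11(13)-trien-12,6-olid-8-yl (E)-2-methylbut-2-enoate
Conditions: O2, tetraphenylporphyrin (cat.), visible light (>450 nm), CH2Cl2, −30 °C
Reagents that add atoms: dioxygen, O=O
Why: Schenck ene reaction, in which singlet oxygen attacks only the electron-rich trisubstituted C4=C5 alkene (the 1,1-disubstituted C10=C14 and the conjugated alkenes are inert), bonds to C5 from the exposed outer face of the E alkene held by the trans lactone (the face peracids take in 6,12-olides of this type), which sets C5 as S, and removes hydrogen from the C15 methyl group on the more substituted side to give the exocyclic C4=C15 bond.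

Step 16
Reactants: 28 the 5-hydroperoxide
Product: 30 (2S,5S,6S,7R,8S)-2,5-epoxy-2-hydroxygermacra-4(15),10(14),11(13)-trien-12,6-olid-8-yl (E)-2-methylbut-2-enoate (CNP0307443.2), via 5-hydroxy-2-ketone 29 (not isolated)
Conditions: Me2S, CH2Cl2, 0 °C to rt; pH 7 work-up, no acid
Reagents that add atoms: none
Why: Sulfide reduction of the O–O bond leaves the C5–O bond and its configuration intact, and the 5-hydroxyl of 29 then adds across the ring to the C2 ketone (oxolane closure by transannular hemiketalisation), with C2 set thermodynamically as S because only the cis 2,5-bridge can span the ten-membered ring and the hemiketal equilibrates, while the neutral medium avoids dehydration to the furan.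

**Compound list**

1 | 3-chloro-2-(chloromethyl)prop-1-ene | C=C(CCl)CCl | starting material
2 | 3-chloro-2-[(tributylstannyl)methyl]prop-1-ene (not isolated) | C=C(CCl)C[Sn](CCCC)(CCCC)CCCC | intermediate
3 | 2-methylenepropane-1,3-diylbis(tributylstannane) | C=C(C[Sn](CCCC)(CCCC)CCCC)C[Sn](CCCC)(CCCC)CCCC | intermediate
4 | 3,3-diethoxyprop-1-yne | C#CC(OCC)OCC | starting material
5 | lithium 3,3-diethoxyprop-1-yn-1-ide (not isolated) | [Li]C#CC(OCC)OCC | intermediate
6 | methyl 4,4-diethoxybut-2-ynoate | CCOC(OCC)C#CC(=O)OC | intermediate
7 | methyl 4-oxobut-2-ynoate | COC(=O)C#CC=O | intermediate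
8 | methyl (4S)-4-[(tributylstannyl)oxy]-6-[(tributylstannyl)methyl]hept-6-en-2-ynoate (not isolated) | COC(=O)C#C[C@@H](O[Sn](CCCC)(CCCC)CCCC)CC(=C)C[Sn](CCCC)(CCCC)CCCC | intermediate
9 | methyl (4S)-4-hydroxy-6-[(tributylstannyl)methyl]hept-6-en-2-ynoate | COC(=O)C#C[C@@H](O)CC(=C)C[Sn](CCCC)(CCCC)CCCC | intermediate
10 | methyl (4S)-4-[(triethylsilyl)oxy]-6-[(tributylstannyl)methyl]hept-6-en-2-ynoate | COC(=O)C#C[C@@H](O[Si](CC)(CC)CC)CC(=C)C[Sn](CCCC)(CCCC)CCCC | intermediate
11 | 2-(iodomethyl)-4,4,5,5-tetramethyl-1,3,2-dioxaborolane | ICB1OC(C)(C)C(C)(C)O1 | starting material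
12 | methyl (2E,4S)-2-(diisobutylalumanyl)-4-[(triethylsilyl)oxy]-6-[(tributylstannyl)methyl]hepta-2,6-dienoate (not isolated; Al cis to H, C4 cis to the ester) | COC(=O)/C([Al](CC(C)C)CC(C)C)=C\[C@@H](O[Si](CC)(CC)CC)CC(=C)C[Sn](CCCC)(CCCC)CCCC | intermediate
13 | methyl (2Z,4S)-2-[(4,4,5,5-tetramethyl-1,3,2-dioxaborolan-2-yl)methyl]-4-[(triethylsilyl)oxy]-6-[(tributylstannyl)methyl]hepta-2,6-dienoate | COC(=O)/C(CB1OC(C)(C)C(C)(C)O1)=C\[C@@H](O[Si](CC)(CC)CC)CC(=C)C[Sn](CCCC)(CCCC)CCCC | intermediate
14 | prenyl acetate (3-methylbut-2-en-1-yl acetate) | CC(C)=CCOC(C)=O | starting material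
15 | (E)-4-hydroxy-3-methylbut-2-en-1-yl acetate | OC/C(C)=C/COC(C)=O | intermediate
16 | (E)-3-methyl-4-[(methylsulfonyl)oxy]but-2-en-1-yl acetate (not isolated) | CS(=O)(=O)OC/C(C)=C/COC(C)=O | intermediate
17 | (E)-4-chloro-3-methylbut-2-en-1-yl acetate | ClC/C(C)=C/COC(C)=O | intermediate
18 | (E)-4-chloro-3-methylbut-2-en-1-ol | ClC/C(C)=C/CO | intermediate
19 | (E)-4-chloro-3-methylbut-2-enal | ClC/C(C)=C/C=O | intermediate
20 | methyl (3S,4R,5E)-7-chloro-6-methyl-2-methylidene-4-[(4,4,5,5-tetramethyl-1,3,2-dioxaborolan-2-yl)oxy]-3-[(1S)-1-[(triethylsilyl)oxy]-3-[(tributylstannyl)methyl]but-3-en-1-yl]hept-5-enoate (not isolated) | CCCC[Sn](CCCC)(CCCC)CC(=C)C[C@H](O[Si](CC)(CC)CC)[C@@H](C(=C)C(=O)OC)[C@H](OB1OC(C)(C)C(C)(C)O1)/C=C(\C)CCl | intermediate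
21 | (4S,5R)-5-[(E)-3-chloro-2-methylprop-1-en-1-yl]-3-methylidene-4-[(1S)-1-[(triethylsilyl)oxy]-3-[(tributylstannyl)methyl]but-3-en-1-yl]oxolan-2-one | CCCC[Sn](CCCC)(CCCC)CC(=C)C[C@H](O[Si](CC)(CC)CC)[C@H]1C(=C)C(=O)O[C@@H]1/C=C(\C)CCl | intermediate
22 | (4R,5R)-5-[(E)-3-chloro-2-methylprop-1-en-1-yl]-4-[(1S)-1-hydroxy-3-[(tributylstannyl)methyl]but-3-en-1-yl]-3-methylideneoxolan-2-one | CCCC[Sn](CCCC)(CCCC)CC(=C)C[C@H](O)[C@H]1C(=C)C(=O)O[C@@H]1/C=C(\C)CCl | intermediate
23 | tiglic acid ((E)-2-methylbut-2-enoic acid) | C/C=C(\C)C(=O)O | starting material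
24 | (E)-2-methylbut-2-enoic 2,4,6-trichlorobenzoic anhydride (not isolated) | C/C=C(\C)C(=O)OC(=O)c1c(Cl)cc(Cl)cc1Cl | intermediate
25 | (1S)-1-[(2R,3R)-2-[(E)-3-chloro-2-methylprop-1-en-1-yl]-4-methylidene-5-oxooxolan-3-yl]-3-[(tributylstannyl)methyl]but-3-en-1-yl (E)-2-methylbut-2-enoate | CCCC[Sn](CCCC)(CCCC)CC(=C)C[C@H](OC(=O)/C(C)=C/C)[C@H]1C(=C)C(=O)O[C@@H]1/C=C(\C)CCl | intermediate
26 | carbon monoxide | [C-]#[O+] | starting material
27 | (4E,6R,7R,8S)-2-oxogermacra-4,10(14),11(13)-trien-12,6-olid-8-yl (E)-2-methylbut-2-enoate | C=C1C[C@H](OC(=O)/C(C)=C/C)[C@H]2C(=C)C(=O)O[C@@H]2/C=C(\C)CC(=O)C1 | intermediate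
28 | (5S,6S,7R,8S)-5-hydroperoxy-2-oxogermacra-4(15),10(14),11(13)-trien-12,6-olid-8-yl (E)-2-methylbut-2-enoate | C=C1C[C@H](OC(=O)/C(C)=C/C)[C@H]2C(=C)C(=O)O[C@@H]2[C@@H](OO)C(=C)CC(=O)C1 | intermediate
29 | (5S,6S,7R,8S)-5-hydroxy-2-oxogermacra-4(15),10(14),11(13)-trien-12,6-olid-8-yl (E)-2-methylbut-2-enoate (not isolated) | C=C1C[C@H](OC(=O)/C(C)=C/C)[C@H]2C(=C)C(=O)O[C@@H]2[C@@H](O)C(=C)CC(=O)C1 | intermediate
30 | (2S,5S,6S,7R,8S)-2,5-epoxy-2-hydroxygermacra-4(15),10(14),11(13)-trien-12,6-olid-8-yl (E)-2-methylbut-2-enoate (CNP0307443.2) | C=C1C[C@H](OC(=O)/C(C)=C/C)[C@H]2C(=C)C(=O)O[C@@H]2[C@H]2O[C@@](O)(C1)CC2=C | target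

**Step count**

Total: 16 steps. Longest linear sequence: 11 steps (4 → 6 → 7 → 9 → 10 → 13 → 21 → 22 → 25 → 27 → 28 → 30).

**Steps most likely to fail**

1. Step 14 (carbonylative ring closure). Transmetallation of the tethered stannane to the acylpalladium may be too slow, so that oligomerisation, CO-free allyl–allyl coupling or drift of the β,γ-alkenes into conjugation takes over.
The fallback sets out from seco tiglate 25 and comes back to the route at ketone 27. C2 is still taken from CO, but as a formyl group: palladium-catalysed formylation of the allylic chloride (Pd(PPh3)4, CO, slow addition of Bu3SnH, THF, 50 °C), a known reaction of allyl halides, should give the seco β,γ-unsaturated aldehyde F1. BF3·OEt2 in CH2Cl2 at −78 °C under high dilution then closes the ring at C1–C2 by the known Lewis acid-promoted addition of an allylstannane to an aldehyde, again without a regiochemical question because C1 and C14 are equivalent, to give the 2-hydroxy macrocycle F2 as a mixture of C2 epimers. Dess–Martin periodinane buffered with NaHCO3 oxidises F2 to 27.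

2. Step 11 (fragment union). The electron-poor, γ-substituted boronate may add too slowly to the enal without acid, so that prolonged heating erodes the allylstannane, leaves the hydroxy ester unclosed, or gives poor face selectivity relative to C8.
The fallback sets out from silyl ynoate 10 (with enal 19) and comes back at lactone 21, replacing boron by chromium. Hydroalumination as in step 6 with capture of the alanyl acrylate by gaseous formaldehyde should give the (Z)-2-(hydroxymethyl) enoate F3, and CBr4/PPh3 converts it into the allylic bromide F4. CrCl2 in THF at 0 °C to rt with 19 (Nozaki–Hiyama allylation, divalent chromium) forms an allylchromium species from the activated bromide before the allylic chloride reacts. This adds to the aldehyde through a chair transition state with anti selectivity, and the chromium alkoxide lactonises to 21.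

3. Step 15 (singlet-oxygen ene reaction). Hydrogen may be taken from C3 next to the ketone instead of from C15, or the alkene, deactivated by the allylic lactone oxygen, may react too slowly and let the hydroperoxide decompose.
The fallback sets out from ketone 27 and comes back at hydroxy ketone 29, which closes to 30 as in step 16. mCPBA/NaHCO3 in CH2Cl2 at 0 °C epoxidises the trisubstituted alkene on the same outer face to the 4,5-epoxide F5, so oxygen is fixed on C5. Cp2TiCl (trivalent titanium, made from Cp2TiCl2 and Mn powder, THF, rt) then opens the epoxide homolytically to the tertiary C4 radical, which loses hydrogen from the C15 methyl group, the usual course with trisubstituted epoxides, to give the 5-hydroxy-4(15)-ene 29.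

**Further compounds**

F1 | step 14 | (1S)-1-[(2R,3R)-2-[(E)-2-methyl-4-oxobut-1-en-1-yl]-4-methylidene-5-oxooxolan-3-yl]-3-[(tributylstannyl)methyl]but-3-en-1-yl (E)-2-methylbut-2-enoate | CCCC[Sn](CCCC)(CCCC)CC(=C)C[C@H](OC(=O)/C(C)=C/C)[C@H]1C(=C)C(=O)O[C@@H]1/C=C(\C)CC=O
F2 | step 14 | (4E,6R,7R,8S)-2-hydroxygermacra-4,10(14),11(13)-trien-12,6-olid-8-yl (E)-2-methylbut-2-enoate (C2 epimers) | C=C1C[C@H](OC(=O)/C(C)=C/C)[C@H]2C(=C)C(=O)O[C@@H]2/C=C(\C)CC(O)C1
F3 | step 11 | methyl (2Z,4S)-2-(hydroxymethyl)-4-[(triethylsilyl)oxy]-6-[(tributylstannyl)methyl]hepta-2,6-dienoate | COC(=O)/C(CO)=C\[C@@H](O[Si](CC)(CC)CC)CC(=C)C[Sn](CCCC)(CCCC)CCCC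
F4 | step 11 | methyl (2E,4S)-2-(bromomethyl)-4-[(triethylsilyl)oxy]-6-[(tributylstannyl)methyl]hepta-2,6-dienoate | COC(=O)/C(CBr)=C\[C@@H](O[Si](CC)(CC)CC)CC(=C)C[Sn](CCCC)(CCCC)CCCC
F5 | step 15 | 4,5-epoxide of ketone 27 (oxygen on the C5 face that carries the hydroperoxide in 28) | C=C1C[C@H](OC(=O)/C(C)=C/C)[C@H]2C(=C)C(=O)O[C@@H]2[C@H]2O[C@]2(C)CC(=O)C1
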